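**Retrosynthetic overview**
- The strategy rests on the single ring: a benzene carrying only two substituents, para to each other, the OH on C4 and the CH2CH2O–acyl chain on C1. C3–C4–C5–C6 (with the oxygen on C4) map onto a 2-silyloxybuta-1,3-diene and C1–C2 onto a terminal alkyne.
- The target is traced back, by desilylation and dehydrogenation, to a cyclohexa-1,4-diene silyl enol ether. Cutting its ring bonds C1–C6 and C2–C3 (formal [4+2] with the CoBr2(dppe)/Zn/ZnI2 catalyst) gives but-3-yn-1-yl heptatriacontanoate and 2-(trimethylsilyloxy)buta-1,3-diene.
- The alkynyl ester comes from heptatriacontanoic acid and but-3-yn-1-ol. The C37 acid comes from a C22 Grignard reagent and 15-bromopentadecanoic acid by Li2CuCl4-catalysed C15–C16 coupling.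
- Ring order: the one carbocycle is closed in step 3 and aromatised in step 4. The phenol appears only at the end, so the ester is made on a monofunctional alcohol.

Key step: step 3

Remark: the C37 acid and its esters are waxy and sparingly soluble when cold, so steps 2 to 4 are assumed to be run warm or dilute in chlorinated or aromatic solvents.

**Step 1**
Reactants: 1 1-bromodocosane; 2 15-bromopentadecanoic acid
Product: 5 heptatriacontanoic acid, via docosylmagnesium bromide 3 (not isolated), via chloromagnesium 15-bromopentadecanoate 4 (not isolated)
Conditions: (a) 1 (1.4 equiv), Mg turnings, THF, 50 °C; (b) 2, MeMgCl (1.0 equiv), THF, −20 °C; (c) solution a added to b, Li2CuCl4 (3 mol%), THF, −20 °C to rt; then 1 M HCl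
Reagents that add atoms: none
Why: Kochi-type Li2CuCl4-catalysed sp3–sp3 cross-coupling of a primary alkyl Grignard reagent with a primary alkyl bromide; prior deprotonation with MeMgCl masks the acid as a halomagnesium carboxylate so that the Grignard reagent is spent only on the C–Br bond, and the acid should be freed from neutral hydrocarbon by-products by recrystallisation from hot toluene/acetone.

**Step 2**
Reactants: 5 heptatriacontanoic acid; 6 but-3-yn-1-ol
Product: 7 but-3-yn-1-yl heptatriacontanoate
Conditions: 6 (1.5 equiv), N,N'-diisopropylcarbodiimide (1.2 equiv), DMAP (0.1 equiv), CHCl3, 40 °C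
Reagents that add atoms: none
Why: Steglich esterification of an unhindered acid with a monofunctional primary alcohol; the terminal alkyne is inert to carbodiimide and DMAP, and the warm chloroform keeps the acid in solution.

**Step 3**
Reactants: 7 but-3-yn-1-yl heptatriacontanoate; 8 2-(trimethylsilyloxy)buta-1,3-diene
Product: 9 2-[4-(trimethylsilyloxy)cyclohexa-1,4-dien-1-yl]ethyl heptatriacontanoate
Conditions: 8 (2 equiv), CoBr2(dppe) (10 mol%; dppe = Ph2PCH2CH2PPh2), Zn powder (20 mol%), ZnI2 (20 mol%), CH2Cl2, 30 °C; filtration through Et3N-deactivated silica, used at once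
Reagents that add atoms: none
Why: Zn reduces the divalent cobalt precatalyst CoBr2(dppe) to a monovalent cobalt species and ZnI2 abstracts halide to open coordination sites, so that diene 8 and the terminal alkyne of 7 bind side by side; oxidative cyclisation forms the first C–C bond and gives a trivalent cobalt allyl–vinyl metallacycle, and reductive elimination forms the second bond and returns monovalent cobalt. The closest known reaction type is the cobalt-catalysed neutral Diels–Alder reaction of unactivated terminal alkynes with 2-substituted buta-1,3-dienes, 2-silyloxydienes included. The only ring, the six-membered carbocycle, closes by an intermolecular formal [4+2] cycloaddition in which ring bonds C1–C6 and C2–C3 are both made at the metal, leaving the skipped C1=C2 and C4=C5 double bonds of a cyclohexa-1,4-diene. No stereocentre is formed. The step needs 1,4 (para) over 1,3 (meta) regiochemistry, and the bisphosphine ligand should secure it: in the metallacycle the alkyne substituent is held away from the silyloxy-bearing diene carbon and from the PPh2 groups, so the CH2CH2O chain ends up across the ring from OSiMe3. The alkyne has no activating group, which rules out a thermal Diels–Alder reaction but suits this catalyst; the ester two carbons from the triple bond should not interfere, and the excess of 8 holds back alkyne cyclotrimerisation.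

**Step 4**
Reactants: 9 2-[4-(trimethylsilyloxy)cyclohexa-1,4-dien-1-yl]ethyl heptatriacontanoate
Product: 11 2-(4-hydroxyphenyl)ethyl heptatriacontanoate (CNP0230173.0), via 2-[4-(trimethylsilyloxy)phenyl]ethyl heptatriacontanoate 10 (not isolated)
Conditions: DDQ (1.1 equiv), toluene, rt; filter; then THF, 1 M HCl, rt
Reagents that add atoms: none
Why: oxidative aromatisation, in which DDQ abstracts hydride from a doubly allylic CH2 of the cyclohexa-1,4-diene and proton loss gives the arene; the aryl trimethylsilyl ether should then be cleaved by dilute aqueous acid at rt, under which the primary alkyl ester is not hydrolysed.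

**Compound list**
1 | 1-bromodocosane | CCCCCCCCCCCCCCCCCCCCCCBr | starting material
2 | 15-bromopentadecanoic acid | BrCCCCCCCCCCCCCCC(=O)O | starting material
3 | docosylmagnesium bromide | CCCCCCCCCCCCCCCCCCCCCC[Mg]Br | intermediate
4 | chloromagnesium 15-bromopentadecanoate | BrCCCCCCCCCCCCCCC(=O)O[Mg]Cl | intermediate
5 | heptatriacontanoic acid | CCCCCCCCCCCCCCCCCCCCCCCCCCCCCCCCCCCCC(=O)O | intermediate
6 | but-3-yn-1-ol | OCCC#C | starting material
7 | but-3-yn-1-yl heptatriacontanoate | CCCCCCCCCCCCCCCCCCCCCCCCCCCCCCCCCCCCC(=O)OCCC#C | intermediate
8 | 2-(trimethylsilyloxy)buta-1,3-diene | C=CC(=C)O[Si](C)(C)C | starting material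
9 | 2-[4-(trimethylsilyloxy)cyclohexa-1,4-dien-1-yl]ethyl heptatriacontanoate | CCCCCCCCCCCCCCCCCCCCCCCCCCCCCCCCCCCCC(=O)OCCC1=CCC(O[Si](C)(C)C)=CC1 | intermediate
10 | 2-[4-(trimethylsilyloxy)phenyl]ethyl heptatriacontanoate | CCCCCCCCCCCCCCCCCCCCCCCCCCCCCCCCCCCCC(=O)OCCc1ccc(O[Si](C)(C)C)cc1 | intermediate
11 | 2-(4-hydroxyphenyl)ethyl heptatriacontanoate (CNP0230173.0) | CCCCCCCCCCCCCCCCCCCCCCCCCCCCCCCCCCCCC(=O)OCCc1ccc(O)cc1 | target

**Step count**
Total: 4 steps. Longest linear sequence: 4 steps (1 and 2 to 5, 7, 9, 11).

**Steps most likely to fail**

Step 3. Slow turnover of the waxy, sparingly soluble alkynyl ester may let alkyne cyclotrimerisation take over. Loss of regiocontrol would leave a 1,3 isomer that the long chain makes hard to separate, and the silyl enol ether may hydrolyse during isolation. The fallback gives up building the ring and takes the arene from a purchased building block. It sets out from 5. Acylation of commercial 2-[4-(benzyloxy)phenyl]ethan-1-ol with 5 (N,N'-diisopropylcarbodiimide, DMAP, CHCl3, 40 °C) should give 2-[4-(benzyloxy)phenyl]ethyl heptatriacontanoate F1. Hydrogenolysis of the benzyl ether (H2, Pd/C, THF/EtOAc, 40 °C) then comes back to the route at 11.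

Step 4. DDQ may over-oxidise, either by dehydrogenating the silyl enol ether towards a dienone or by attacking the benzylic position of the electron-rich arene. Alternatively the enol ether may hydrolyse before dehydrogenation, leaving an enone that DDQ does not aromatise cleanly. The fallback sets out from 9 and makes the hydrolysis deliberate. Oxalic acid in wet THF at 0 °C should give 2-(4-oxocyclohex-1-en-1-yl)ethyl heptatriacontanoate F2. Aerobic dehydrogenation of this cyclohexenone to the phenol (Pd(O2CCF3)2, 2-(dimethylamino)pyridine, TsOH, O2 at 1 atm, DMSO/chlorobenzene, 80 °C) comes back to the route at 11.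

Step 1. Homocoupling and reduction of the Grignard reagent, together with sluggish coupling at the poorly soluble carboxylate salt, may leave unreacted bromo acid that co-crystallises with the C37 acid. The fallback replaces the sp3–sp3 coupling by olefination and hydrogenation, and sets out from 2. Heating 2 with PPh3 in MeCN should give (14-carboxytetradecyl)triphenylphosphonium bromide F3. Commercial docosan-1-ol is oxidised (TEMPO, PhI(OAc)2, CH2Cl2) to docosanal F4. Wittig reaction of F3 (NaN(SiMe3)2, 2.1 equiv, THF, 0 °C) with F4 should give (15Z)-heptatriacont-15-enoic acid F5; the alkene geometry is of no consequence. Hydrogenation (H2, Pd/C, THF, 40 °C) comes back to the route at 5.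

**Further compounds**
F1 | step 3 | 2-[4-(benzyloxy)phenyl]ethyl heptatriacontanoate | CCCCCCCCCCCCCCCCCCCCCCCCCCCCCCCCCCCCC(=O)OCCc1ccc(OCc2ccccc2)cc1
F2 | step 4 | 2-(4-oxocyclohex-1-en-1-yl)ethyl heptatriacontanoate | CCCCCCCCCCCCCCCCCCCCCCCCCCCCCCCCCCCCC(=O)OCCC1=CCC(=O)CC1
F3 | step 1 | (14-carboxytetradecyl)triphenylphosphonium bromide | OC(=O)CCCCCCCCCCCCCC[P+](c1ccccc1)(c1ccccc1)c1ccccc1.[Br-]
F4 | step 1 | docosanal | CCCCCCCCCCCCCCCCCCCCCC=O
F5 | step 1 | (15Z)-heptatriacont-15-enoic acid | CCCCCCCCCCCCCCCCCCCCC/C=C\CCCCCCCCCCCCCC(=O)O
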